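Ring C of the flavanone (O1–C2–C3–C4, with the 4-hydroxyphenyl group on C2 trans to the flavon-8-yl group on C3) is cut at C3–C4 and O1–C2. Both bonds are made in one enantioselective inverse-demand [4+2] between a phloroglucinaldehyde-derived 4-methoxy o-quinone methide and an (E)-stilbene, which closes ring C and sets C2 and C3. The stilbene is a benzyl-protected luteolin carrying a 4-benzyloxystyryl group at C8 and, at O7, the sulfate already in place as its electron-poor, non-participating 2,2,2-trichloroethyl ester. Afterwards only C4 oxidation and one reductive unmasking remain.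

Key step: step 10

Remark: the target is drawn as the free hydrogen sulfate; step 12 delivers it as the ammonium salt, the form in which an aryl sulfate is handled, and the lists show the neutral acid.
Remark: precedent does not tell which antipode of the phosphoric acid leads to the (2R,3S) series; (R)-TRIP is written, and its mirror image is taken if the first analysis shows the opposite sense.

Step 1
Reactants: 1 2,4,6-trihydroxybenzaldehyde
Product: 2 2,4-bis(benzyloxy)-6-hydroxybenzaldehyde
Conditions: BnBr (2.1 equiv), K2CO3 (2.2 equiv), DMF, 0 °C → rt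
Reagents that add atoms: benzyl bromide, BrCc1ccccc1
Why: Williamson ether synthesis: with two equivalents of halide the 2- and 4-hydroxyls are alkylated, while the hydroxyl that stays hydrogen-bonded to the formyl group, the least nucleophilic one, is left free as the future ring oxygen O1.

Step 2
Reactants: 3 4-(benzyloxy)benzaldehyde
Product: 4 1-(benzyloxy)-4-ethenylbenzene (4-benzyloxystyrene)
Conditions: Ph3PCH3Br, KOtBu, THF, 0 °C → rt
Reagents that add atoms: methyltriphenylphosphonium bromide, C[P+](c1ccccc1)(c1ccccc1)c1ccccc1.[Br-]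
Why: Wittig methylenation of a non-enolisable aromatic aldehyde with the unstabilised ylide gives the terminal alkene directly.

Step 3
Reactants: 5 2,4,6-trihydroxyacetophenone
Product: 6 1-[2,6-dihydroxy-4-(methoxymethoxy)phenyl]ethanone
Conditions: MOMCl (1.0 equiv), i-Pr2NEt (1.1 equiv), THF–CH2Cl2, 0 °C
Reagents that add atoms: chloromethyl methyl ether, COCCl
Why: Williamson-type O-alkylation (acetal protection): the 4-hydroxyl, para to the acetyl group and not held in a hydrogen bond, is the most acidic and accessible, so one equivalent of MOMCl should go there, and over-alkylated material is removed by chromatography.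

Step 4
Reactants: 6 1-[2,6-dihydroxy-4-(methoxymethoxy)phenyl]ethanone
Product: 7 1-[2-(benzyloxy)-6-hydroxy-4-(methoxymethoxy)phenyl]ethanone
Conditions: BnBr (1.05 equiv), K2CO3 (1.1 equiv), acetone, reflux
Reagents that add atoms: benzyl bromide, BrCc1ccccc1
Why: Williamson ether synthesis: one of the two equivalent chelated hydroxyls is benzylated, after which the remaining one is tied strongly to the carbonyl and resists a second alkylation.

Step 5
Reactants: 7 1-[2-(benzyloxy)-6-hydroxy-4-(methoxymethoxy)phenyl]ethanone, 8 3,4-bis(benzyloxy)benzaldehyde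
Product: 9 (E)-1-[2-(benzyloxy)-6-hydroxy-4-(methoxymethoxy)phenyl]-3-[3,4-bis(benzyloxy)phenyl]prop-2-en-1-one
Conditions: KOH (50% aq.), EtOH–THF, rt
Reagents that add atoms: none
Why: Claisen–Schmidt condensation of the methyl ketone with a non-enolisable aldehyde, the E alkene arising from E1cB dehydration under thermodynamic control; any flavanone formed by oxa-Michael closure is converted along with the chalcone in step 6.

Step 6
Reactants: 9 (E)-1-[2-(benzyloxy)-6-hydroxy-4-(methoxymethoxy)phenyl]-3-[3,4-bis(benzyloxy)phenyl]prop-2-en-1-one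
Product: 11 5-(benzyloxy)-2-[3,4-bis(benzyloxy)phenyl]-7-hydroxy-4H-chromen-4-one, via MOM-protected flavone 10 (not isolated)
Conditions: I2 (10 mol %), DMSO, 120 °C; then 3 M aq. HCl, THF, 50 °C
Reagents that add atoms: none
Why: Iodine/DMSO oxidative cyclisation of a 2'-hydroxychalcone (oxa-Michael addition, α-iodination and elimination, DMSO as terminal oxidant) gives the flavone through the only free hydroxyl, and the acid-labile MOM acetal is then hydrolysed completely while the benzyl ethers stay.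

Step 7
Reactants: 11 5-(benzyloxy)-2-[3,4-bis(benzyloxy)phenyl]-7-hydroxy-4H-chromen-4-one
Product: 12 5-(benzyloxy)-2-[3,4-bis(benzyloxy)phenyl]-7-hydroxy-8-iodo-4H-chromen-4-one
Conditions: NIS (1.05 equiv), DMF, 0 °C → rt, dark
Reagents that add atoms: N-iodosuccinimide, O=C1CCC(=O)N1I
Why: Electrophilic aromatic iodination: C8 is ortho to the free 7-hydroxyl and para to the 5-alkoxy group, the site at which 5-O-alkylated 5,7-dioxygenated flavones are iodinated, whereas C6 is shielded by the 5-benzyloxy group and the B ring is deactivated by the conjugated pyranone.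

Step 8
Reactants: 12 5-(benzyloxy)-2-[3,4-bis(benzyloxy)phenyl]-7-hydroxy-8-iodo-4H-chromen-4-one, 4 1-(benzyloxy)-4-ethenylbenzene
Product: 13 5-(benzyloxy)-2-[3,4-bis(benzyloxy)phenyl]-8-[(E)-2-(4-benzyloxyphenyl)ethenyl]-7-hydroxy-4H-chromen-4-one
Conditions: Pd(OAc)2 (5 mol %), P(o-tol)3 (15 mol %), Et3N, DMF, 90 °C
Reagents that add atoms: none
Why: Mizoroki–Heck reaction: oxidative addition into the aryl iodide, syn insertion at the unsubstituted styrene carbon and syn β-hydride elimination give the E-stilbene, and no oxidant is present that could turn the o-hydroxystilbene into a benzofuran.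

Step 9
Reactants: 13 5-(benzyloxy)-2-[3,4-bis(benzyloxy)phenyl]-8-[(E)-2-(4-benzyloxyphenyl)ethenyl]-7-hydroxy-4H-chromen-4-one
Product: 14 5-(benzyloxy)-2-[3,4-bis(benzyloxy)phenyl]-8-[(E)-2-(4-benzyloxyphenyl)ethenyl]-4-oxo-4H-chromen-7-yl 2,2,2-trichloroethyl sulfate
Conditions: Cl3CCH2OSO2Cl (1.5 equiv), Et3N, DMAP, THF, 0 °C → rt
Reagents that add atoms: 2,2,2-trichloroethyl chlorosulfate, ClS(=O)(=O)OCC(Cl)(Cl)Cl
Why: DMAP-catalysed O-sulfonylation of the acidic 7-hydroxyl with a chlorosulfate ester places the future sulfate as a neutral, acid-stable diester that withdraws electron density from the flavone A ring and cannot act as a neighbouring group.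

Step 10
Reactants: 2 2,4-bis(benzyloxy)-6-hydroxybenzaldehyde, 14 5-(benzyloxy)-2-[3,4-bis(benzyloxy)phenyl]-8-[(E)-2-(4-benzyloxyphenyl)ethenyl]-4-oxo-4H-chromen-7-yl 2,2,2-trichloroethyl sulfate, 15 trimethyl orthoformate
Product: 18 5-(benzyloxy)-2-[3,4-bis(benzyloxy)phenyl]-8-[(2R,3R,4R)-5,7-bis(benzyloxy)-2-(4-benzyloxyphenyl)-4-methoxy-3,4-dihydro-2H-chromen-3-yl]-4-oxo-4H-chromen-7-yl 2,2,2-trichloroethyl sulfate (2,3-trans-3,4-trans), via dimethyl acetal 16 (not isolated), via o-quinone methide 17 (not isolated)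
Conditions: (R)-TRIP (10 mol %), 5 Å MS, CH2Cl2, −20 °C → rt; 2 (1.5 equiv), 15 (3 equiv)
Reagents that add atoms: none
Why: Proposed new method: the acid and 15 turn 2 into acetal 16, which loses methanol to the 4-methoxy o-quinone methide 17 held by the chiral phosphate as a hydrogen-bonded ion pair; the stilbene carbon bearing the flavonyl group attacks its methide carbon (C3–C4) and the quinone oxygen then closes onto the 4-benzyloxybenzyl cation (O1–C2), an asynchronous inverse-demand hetero-Diels–Alder reaction. The closest known reactions are the acid-promoted [4+2] of salicylaldehyde-acetal-derived o-quinone methides with styrenes to 2-aryl-4-alkoxychromans and phosphoric-acid-controlled o-quinone methide cycloadditions, neither of which has been shown with catalyst control over a 1,2-diaryl alkene. Ring C closes as a six-membered pyran in a suprafacial [4+2] mode, the second bond arising by 6-exo-trig capture of the quinoid benzylic cation by oxygen. C3 and C4 are set in the C–C bond-forming event on the alkene face left open by the 3,3'-aryl groups of the phosphate, C2 follows from the E geometry as 2,3-trans (also the outcome if the cation lives long enough to rotate), and the C4 methoxy centre, expected trans to the C3 aryl group, is erased in step 11. The step needs regioselectivity, secured because the coplanar 4-benzyloxyphenyl ring stabilises charge at C2 whereas the flavonyl ring is twisted by two ortho substituents and drained by the pyranone carbonyl and the sulfate diester at O7, which, unlike an acyloxy group, cannot bridge to an adjacent cation. It also needs enantioselectivity, for which the only handle is the phosphate bound to the quinone methide O–H, and that is why the risk of the route sits here.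

Step 11
Reactants: 18 5-(benzyloxy)-2-[3,4-bis(benzyloxy)phenyl]-8-[(2R,3R,4R)-5,7-bis(benzyloxy)-2-(4-benzyloxyphenyl)-4-methoxy-3,4-dihydro-2H-chromen-3-yl]-4-oxo-4H-chromen-7-yl 2,2,2-trichloroethyl sulfate
Product: 20 5-(benzyloxy)-2-[3,4-bis(benzyloxy)phenyl]-8-[(2R,3S)-5,7-bis(benzyloxy)-2-(4-benzyloxyphenyl)-4-oxo-3,4-dihydro-2H-chromen-3-yl]-4-oxo-4H-chromen-7-yl 2,2,2-trichloroethyl sulfate, via C4 hemiketal 19 (not isolated)
Conditions: DDQ (2 equiv), CH2Cl2–pH 7 phosphate buffer (10:1), 0 °C → rt, dark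
Reagents that add atoms: water, O
Why: DDQ oxidation of an electron-rich benzylic ether: hydride abstraction from C4–H, activated by the 5,7-dialkoxy ring and the methoxy group, gives an oxocarbenium ion that water converts into hemiketal 19 and then the ketone, leaving C2 and C3 untouched, and the 2,3-trans arrangement is the stable one even if C3 enolises.

Step 12
Reactants: 20 5-(benzyloxy)-2-[3,4-bis(benzyloxy)phenyl]-8-[(2R,3S)-5,7-bis(benzyloxy)-2-(4-benzyloxyphenyl)-4-oxo-3,4-dihydro-2H-chromen-3-yl]-4-oxo-4H-chromen-7-yl 2,2,2-trichloroethyl sulfate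
Product: 21 8-[(2R,3S)-5,7-dihydroxy-2-(4-hydroxyphenyl)-4-oxo-3,4-dihydro-2H-chromen-3-yl]-2-(3,4-dihydroxyphenyl)-5-hydroxy-4-oxo-4H-chromen-7-yl hydrogen sulfate (CNP0314990.1, isolated as ammonium salt)
Conditions: 10% Pd/C, HCO2NH4 (20 equiv), MeOH–THF, rt
Reagents that add atoms: none
Why: Palladium-catalysed transfer hydrogenolysis cleaves the six O-benzyl ethers and, by reductive β-elimination, the trichloroethyl ester, the established release of aryl sulfates from this protecting group, under buffered neutral conditions that should leave the flavanone stereocentres and the sulfate intact.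

Compound list
1 | 2,4,6-trihydroxybenzaldehyde | O=Cc1c(O)cc(O)cc1O | starting material
2 | 2,4-bis(benzyloxy)-6-hydroxybenzaldehyde | O=Cc1c(O)cc(OCc2ccccc2)cc1OCc1ccccc1 | intermediate
3 | 4-(benzyloxy)benzaldehyde | O=Cc1ccc(OCc2ccccc2)cc1 | starting material
4 | 1-(benzyloxy)-4-ethenylbenzene | C=Cc1ccc(OCc2ccccc2)cc1 | intermediate
5 | 2,4,6-trihydroxyacetophenone | CC(=O)c1c(O)cc(O)cc1O | starting material
6 | 1-[2,6-dihydroxy-4-(methoxymethoxy)phenyl]ethanone | CC(=O)c1c(O)cc(OCOC)cc1O | intermediate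
7 | 1-[2-(benzyloxy)-6-hydroxy-4-(methoxymethoxy)phenyl]ethanone | CC(=O)c1c(O)cc(OCOC)cc1OCc1ccccc1 | intermediate
8 | 3,4-bis(benzyloxy)benzaldehyde | O=Cc1ccc(OCc2ccccc2)c(OCc2ccccc2)c1 | starting material
9 | (E)-1-[2-(benzyloxy)-6-hydroxy-4-(methoxymethoxy)phenyl]-3-[3,4-bis(benzyloxy)phenyl]prop-2-en-1-one | O=C(/C=C/c1ccc(OCc2ccccc2)c(OCc2ccccc2)c1)c1c(O)cc(OCOC)cc1OCc1ccccc1 | intermediate
10 | 5-(benzyloxy)-2-[3,4-bis(benzyloxy)phenyl]-7-(methoxymethoxy)-4H-chromen-4-one | O=c1cc(-c2ccc(OCc3ccccc3)c(OCc3ccccc3)c2)oc2cc(OCOC)cc(OCc3ccccc3)c12 | intermediate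
11 | 5-(benzyloxy)-2-[3,4-bis(benzyloxy)phenyl]-7-hydroxy-4H-chromen-4-one | O=c1cc(-c2ccc(OCc3ccccc3)c(OCc3ccccc3)c2)oc2cc(O)cc(OCc3ccccc3)c12 | intermediate
12 | 5-(benzyloxy)-2-[3,4-bis(benzyloxy)phenyl]-7-hydroxy-8-iodo-4H-chromen-4-one | O=c1cc(-c2ccc(OCc3ccccc3)c(OCc3ccccc3)c2)oc2c(I)c(O)cc(OCc3ccccc3)c12 | intermediate
13 | 5-(benzyloxy)-2-[3,4-bis(benzyloxy)phenyl]-8-[(E)-2-(4-benzyloxyphenyl)ethenyl]-7-hydroxy-4H-chromen-4-one | O=c1cc(-c2ccc(OCc3ccccc3)c(OCc3ccccc3)c2)oc2c(/C=C/c3ccc(OCc4ccccc4)cc3)c(O)cc(OCc3ccccc3)c12 | intermediate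
14 | 5-(benzyloxy)-2-[3,4-bis(benzyloxy)phenyl]-8-[(E)-2-(4-benzyloxyphenyl)ethenyl]-4-oxo-4H-chromen-7-yl 2,2,2-trichloroethyl sulfate | O=c1cc(-c2ccc(OCc3ccccc3)c(OCc3ccccc3)c2)oc2c(/C=C/c3ccc(OCc4ccccc4)cc3)c(OS(=O)(=O)OCC(Cl)(Cl)Cl)cc(OCc3ccccc3)c12 | intermediate
15 | trimethyl orthoformate | COC(OC)OC | starting material
16 | 3,5-bis(benzyloxy)-2-(dimethoxymethyl)phenol | COC(OC)c1c(O)cc(OCc2ccccc2)cc1OCc1ccccc1 | intermediate
17 | (6E)-3,5-bis(benzyloxy)-6-(methoxymethylidene)cyclohexa-2,4-dien-1-one (drawn as the E isomer; present as its phosphate-bound O–H form) | CO/C=C1/C(=O)C=C(OCc2ccccc2)C=C1OCc1ccccc1 | intermediate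
18 | 5-(benzyloxy)-2-[3,4-bis(benzyloxy)phenyl]-8-[(2R,3R,4R)-5,7-bis(benzyloxy)-2-(4-benzyloxyphenyl)-4-methoxy-3,4-dihydro-2H-chromen-3-yl]-4-oxo-4H-chromen-7-yl 2,2,2-trichloroethyl sulfate | CO[C@H]1c2c(OCc3ccccc3)cc(OCc3ccccc3)cc2O[C@@H](c2ccc(OCc3ccccc3)cc2)[C@@H]1c1c(OS(=O)(=O)OCC(Cl)(Cl)Cl)cc(OCc3ccccc3)c2c(=O)cc(-c3ccc(OCc4ccccc4)c(OCc4ccccc4)c3)oc12 | intermediate
19 | 5-(benzyloxy)-2-[3,4-bis(benzyloxy)phenyl]-8-[(2R,3S)-5,7-bis(benzyloxy)-2-(4-benzyloxyphenyl)-4-hydroxy-4-methoxy-3,4-dihydro-2H-chromen-3-yl]-4-oxo-4H-chromen-7-yl 2,2,2-trichloroethyl sulfate (C4 configuration not defined) | COC1(O)c2c(OCc3ccccc3)cc(OCc3ccccc3)cc2O[C@@H](c2ccc(OCc3ccccc3)cc2)[C@@H]1c1c(OS(=O)(=O)OCC(Cl)(Cl)Cl)cc(OCc3ccccc3)c2c(=O)cc(-c3ccc(OCc4ccccc4)c(OCc4ccccc4)c3)oc12 | intermediate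
20 | 5-(benzyloxy)-2-[3,4-bis(benzyloxy)phenyl]-8-[(2R,3S)-5,7-bis(benzyloxy)-2-(4-benzyloxyphenyl)-4-oxo-3,4-dihydro-2H-chromen-3-yl]-4-oxo-4H-chromen-7-yl 2,2,2-trichloroethyl sulfate | O=C1c2c(OCc3ccccc3)cc(OCc3ccccc3)cc2O[C@@H](c2ccc(OCc3ccccc3)cc2)[C@@H]1c1c(OS(=O)(=O)OCC(Cl)(Cl)Cl)cc(OCc3ccccc3)c2c(=O)cc(-c3ccc(OCc4ccccc4)c(OCc4ccccc4)c3)oc12 | intermediate
21 | 8-[(2R,3S)-5,7-dihydroxy-2-(4-hydroxyphenyl)-4-oxo-3,4-dihydro-2H-chromen-3-yl]-2-(3,4-dihydroxyphenyl)-5-hydroxy-4-oxo-4H-chromen-7-yl hydrogen sulfate | O=C1c2c(O)cc(O)cc2O[C@@H](c2ccc(O)cc2)[C@@H]1c1c(OS(=O)(=O)O)cc(O)c2c(=O)cc(-c3ccc(O)c(O)c3)oc12 | target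

Total steps: 12. Longest linear sequence: 10 steps (5 → 21, steps 3 to 12).

Steps most likely to fail

Step 10 (the proposed new method). The phosphate ion pair may not discriminate the two faces of an alkene that offers it no hydrogen-bond donor, and the basic pyranone carbonyl of 14 may sequester the weak acid so that ionisation of the acetal stalls. The fallback sets out from 2, 14 and 15 and uses the known acid-promoted o-quinone methide/styrene [4+2] without asymmetric induction: a strong achiral acid (TfOH or Sc(OTf)3, 5 mol %, CH2Cl2, −40 °C) should give the all-trans cycloadduct as a racemate, that is 18 together with its (2S,3S,4S) mirror image F1. The racemate is resolved by preparative HPLC on an amylose tris(3,5-dimethylphenylcarbamate) phase, and the route is rejoined at 18.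

Step 11. Hydride abstraction may not stay at C4: the C2–H next to the 4-benzyloxyphenyl ring can compete, and the oxocarbenium ion can lose H3 and be oxidised further towards the flavone level before water traps it. The fallback sets out from 18 and separates ionisation from oxidation. Catalytic p-TsOH in THF–water (4:1) at rt should exchange the benzylic methyl ether for hydroxyl through the same stabilised C4 cation, giving the flavan-4-ol F2. Dess–Martin periodinane with NaHCO3 in CH2Cl2 then gives the ketone, and the route is rejoined at 20.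

Step 12. Seven reductive events run in one flask, so the trichloroethyl group may be dechlorinated without fragmenting, the flavone C2–C3 bond may be saturated by the formate/palladium system, or released HCl may hydrolyse the sulfate. The fallback sets out from 20 and unmasks in two stages. Zinc dust and HCO2NH4 in MeOH–THF at rt remove only the trichloroethyl group by reductive β-elimination, giving the hexabenzyl aryl hydrogen sulfate F3 (as ammonium salt). Hydrogen (1 atm) over Pd/C in MeOH–EtOAc buffered with NH4HCO3 then cleaves the benzyl ethers, and the route ends at 21.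

Further compounds
F1 | step 10 | 5-(benzyloxy)-2-[3,4-bis(benzyloxy)phenyl]-8-[(2S,3S,4S)-5,7-bis(benzyloxy)-2-(4-benzyloxyphenyl)-4-methoxy-3,4-dihydro-2H-chromen-3-yl]-4-oxo-4H-chromen-7-yl 2,2,2-trichloroethyl sulfate (enantiomer of 18) | CO[C@@H]1c2c(OCc3ccccc3)cc(OCc3ccccc3)cc2O[C@H](c2ccc(OCc3ccccc3)cc2)[C@H]1c1c(OS(=O)(=O)OCC(Cl)(Cl)Cl)cc(OCc3ccccc3)c2c(=O)cc(-c3ccc(OCc4ccccc4)c(OCc4ccccc4)c3)oc12
F2 | step 11 | 5-(benzyloxy)-2-[3,4-bis(benzyloxy)phenyl]-8-[(2R,3R,4R)-5,7-bis(benzyloxy)-2-(4-benzyloxyphenyl)-4-hydroxy-3,4-dihydro-2H-chromen-3-yl]-4-oxo-4H-chromen-7-yl 2,2,2-trichloroethyl sulfate | O[C@H]1c2c(OCc3ccccc3)cc(OCc3ccccc3)cc2O[C@@H](c2ccc(OCc3ccccc3)cc2)[C@@H]1c1c(OS(=O)(=O)OCC(Cl)(Cl)Cl)cc(OCc3ccccc3)c2c(=O)cc(-c3ccc(OCc4ccccc4)c(OCc4ccccc4)c3)oc12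
F3 | step 12 | 5-(benzyloxy)-2-[3,4-bis(benzyloxy)phenyl]-8-[(2R,3S)-5,7-bis(benzyloxy)-2-(4-benzyloxyphenyl)-4-oxo-3,4-dihydro-2H-chromen-3-yl]-4-oxo-4H-chromen-7-yl hydrogen sulfate | O=C1c2c(OCc3ccccc3)cc(OCc3ccccc3)cc2O[C@@H](c2ccc(OCc3ccccc3)cc2)[C@@H]1c1c(OS(=O)(=O)O)cc(OCc3ccccc3)c2c(=O)cc(-c3ccc(OCc4ccccc4)c(OCc4ccccc4)c3)oc12
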